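**Retrosynthetic overview**
1. Bibenzyl CH2–CH2 bond (made first): aldehyde 1 is turned by hydrazine 2 into a masked benzyl carbanion and added to the C=O of aldehyde 3 (through hydrazone 4) to give bromo alcohol 5, so two carbonyl carbons are joined.
2. Aryl–CH2 bond of the diarylmethane (key step, made second): the C–Br carbon of 5 is joined to the carbonyl carbon of aldehyde 6, used with reversed polarity as hydrazone 7, to give 8.
3. Last: one hydrogenolysis removes the carbinol OH and both benzyl ethers, 8 → target 9.
4. Rings: none is formed; the three benzene rings are bought intact in 1, 3 and 6, and only the two links between them are built.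

Assumption: 9 has no stereocentre, so "single enantiomer" is read as the compound as drawn; the one carbinol centre made on the way (in 5 and 8) is racemic and is removed in step 3.

**Route**

Step 1
Reactants: 1 2-bromo-3,5-dimethoxybenzaldehyde; 2 hydrazine monohydrate; 3 3-(benzyloxy)benzaldehyde
Product: 5 racemic 1-[3-(benzyloxy)phenyl]-2-(2-bromo-3,5-dimethoxyphenyl)ethan-1-ol, via (E)-(2-bromo-3,5-dimethoxybenzylidene)hydrazine 4 (not isolated)
Conditions: 1 (1.3 equiv), 2 (1.35 equiv), THF, rt, 1 h; then 3 (1.0 equiv), [Ru(p-cymene)Cl2]2 (1 mol%), dmpe (2 mol%), K3PO4 (25 mol%), CsF (50 mol%), THF, 45 °C, argon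
Reagents that add atoms: none
Why: Ruthenium-catalysed hydrazone addition to an aldehyde (a catalytic Wolff–Kishner-type carbonyl umpolung), in which hydrazone 4 bound to divalent ruthenium acts as a benzyl carbanion, adds to the C=O of 3 through a six-membered chair-like transition state and then loses N2, the aryl bromide and benzyl ether being inert; the new carbinol centre forms racemic and is deleted in step 3.

Step 2
Reactants: 5 racemic 1-[3-(benzyloxy)phenyl]-2-(2-bromo-3,5-dimethoxyphenyl)ethan-1-ol; 6 4-(benzyloxy)benzaldehyde; 2 hydrazine monohydrate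
Product: 8 racemic 1-[3-(benzyloxy)phenyl]-2-{2-[4-(benzyloxy)benzyl]-3,5-dimethoxyphenyl}ethan-1-ol, via (E)-[4-(benzyloxy)benzylidene]hydrazine 7 (not isolated)
Conditions: 6 (1.5 equiv), 2 (1.55 equiv), THF, rt, 1 h; then 5 (1.0 equiv), Ni(cod)2 (10 mol%), PMe3 (30 mol%), K3PO4 (2 equiv), THF, 60 °C, argon
Reagents that add atoms: none
Why: Nickel-catalysed deoxygenative cross-coupling of an aldehyde hydrazone with an aryl bromide (Wolff–Kishner-type umpolung cross-coupling), in which zerovalent nickel inserts into the C–Br bond of 5, the deprotonated hydrazone 7 is transferred to nickel and loses N2 to give an aryl(benzyl)nickel species that reductively eliminates the diarylmethane, so the carbonyl carbon of 6 serves as the nucleophile; no new stereocentre is formed and the existing racemic carbinol is untouched.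

Step 3
Reactants: 8 racemic 1-[3-(benzyloxy)phenyl]-2-{2-[4-(benzyloxy)benzyl]-3,5-dimethoxyphenyl}ethan-1-ol
Product: 9 Gymcononopin D, 3-{2-[2-(4-hydroxybenzyl)-3,5-dimethoxyphenyl]ethyl}phenol
Conditions: H2 (3 atm), 10% Pd/C, EtOH, conc. HCl (cat.), 25 °C
Reagents that add atoms: none
Why: Heterogeneous palladium-catalysed hydrogenolysis cleaves both O-benzyl ethers and, with acid assistance (directly or through the stilbene formed by dehydration), reduces the benzylic C–OH to CH2, which erases the only stereocentre and leaves the aryl methyl ethers and the diarylmethane CH2 intact.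

**Compound list**
1 | 2-bromo-3,5-dimethoxybenzaldehyde | COc1cc(C=O)c(Br)c(OC)c1 | starting material
2 | hydrazine monohydrate | NN.O | starting material
3 | 3-(benzyloxy)benzaldehyde | O=Cc1cccc(OCc2ccccc2)c1 | starting material
4 | (E)-(2-bromo-3,5-dimethoxybenzylidene)hydrazine | N/N=C/c1cc(OC)cc(OC)c1Br | intermediate (not isolated)
5 | racemic 1-[3-(benzyloxy)phenyl]-2-(2-bromo-3,5-dimethoxyphenyl)ethan-1-ol | OC(Cc1cc(OC)cc(OC)c1Br)c1cccc(OCc2ccccc2)c1 | intermediate
6 | 4-(benzyloxy)benzaldehyde | O=Cc1ccc(OCc2ccccc2)cc1 | starting material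
7 | (E)-[4-(benzyloxy)benzylidene]hydrazine | N/N=C/c1ccc(OCc2ccccc2)cc1 | intermediate (not isolated)
8 | racemic 1-[3-(benzyloxy)phenyl]-2-{2-[4-(benzyloxy)benzyl]-3,5-dimethoxyphenyl}ethan-1-ol | OC(Cc1cc(OC)cc(OC)c1Cc1ccc(OCc2ccccc2)cc1)c1cccc(OCc2ccccc2)c1 | intermediate
9 | Gymcononopin D, 3-{2-[2-(4-hydroxybenzyl)-3,5-dimethoxyphenyl]ethyl}phenol (achiral) | COc1cc(CCc2cccc(O)c2)c(Cc2ccc(O)cc2)c(OC)c1 | target

**Step count**
Total steps: 3. Longest linear sequence: 3 (1 → 5 → 8 → 9).

**Steps most likely to fail, with fallbacks** (risk order: step 2 > step 1 > step 3)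

Step 1. The risk is hydrazone exchange between 4 and aldehyde 3 (azine and homo-coupled alcohols) or sluggish addition of the ortho-bromo hydrazone. The fallback uses normal polarity, sets out from 1 and comes back to the route at 5. The ylide (methoxymethylidene)triphenylphosphorane F1, made from (methoxymethyl)triphenylphosphonium chloride and KOtBu in THF at 0 °C, converts 1 into the enol ether (E/Z)-2-bromo-1,5-dimethoxy-3-(2-methoxyethenyl)benzene F2. Aqueous 2 M HCl in THF unmasks 2-(2-bromo-3,5-dimethoxyphenyl)acetaldehyde F3, which is used at once. Addition of [3-(benzyloxy)phenyl]magnesium bromide F4 (from 1-(benzyloxy)-3-bromobenzene and Mg in THF) at −78 °C then gives 5.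

Step 2. The bromide of 5 sits between a methoxy group and the CH2CH(OH)Ar chain, and the hydrazone–aryl bromide coupling is unproven for such a di-ortho-substituted partner carrying a free hydroxyl; hydrodebromination of 5 or plain Wolff–Kishner reduction of 7 may win. The fallback sets out from 5 and comes back at 8, replacing the hydrazone by a preformed benzyl nucleophile. [4-(Benzyloxy)benzyl]zinc chloride F5, made from 4-(benzyloxy)benzyl chloride, Zn dust and LiCl in THF at 25 °C, is coupled with 5 under Pd(OAc)2/SPhos in THF at 25–50 °C (Negishi coupling). This catalyst handles di-ortho-substituted bromides and outruns protonolysis of the organozinc by the hydroxyl group. The route still keeps the reversed-polarity bond construction of step 1.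

Step 3. The unactivated benzylic C–OH may resist hydrogenolysis, or the acid may trigger Friedel–Crafts side reactions of the electron-rich rings. The fallback sets out from 8 and comes back at 9, replacing direct C–O hydrogenolysis by base-mediated elimination followed by neutral hydrogenation. MsCl and Et3N in CH2Cl2 at 0 °C give racemic 1-[3-(benzyloxy)phenyl]-2-{2-[4-(benzyloxy)benzyl]-3,5-dimethoxyphenyl}ethyl methanesulfonate F6, which is not isolated. DBU in toluene at 80 °C eliminates it to (E)-1-(benzyloxy)-3-(2-{2-[4-(benzyloxy)benzyl]-3,5-dimethoxyphenyl}ethenyl)benzene F7. H2 (1 atm) over Pd/C in EtOAc–MeOH without acid then saturates the alkene and cleaves both benzyl ethers to give 9.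

**Further compounds**
F1 | step 1 | (methoxymethylidene)triphenylphosphorane | COC=P(c1ccccc1)(c1ccccc1)c1ccccc1
F2 | step 1 | (E/Z)-2-bromo-1,5-dimethoxy-3-(2-methoxyethenyl)benzene (mixture of alkene isomers) | COC=Cc1cc(OC)cc(OC)c1Br
F3 | step 1 | 2-(2-bromo-3,5-dimethoxyphenyl)acetaldehyde | COc1cc(CC=O)c(Br)c(OC)c1
F4 | step 1 | [3-(benzyloxy)phenyl]magnesium bromide | Br[Mg]c1cccc(OCc2ccccc2)c1
F5 | step 2 | [4-(benzyloxy)benzyl]zinc chloride | Cl[Zn]Cc1ccc(OCc2ccccc2)cc1
F6 | step 3 | racemic 1-[3-(benzyloxy)phenyl]-2-{2-[4-(benzyloxy)benzyl]-3,5-dimethoxyphenyl}ethyl methanesulfonate | CS(=O)(=O)OC(Cc1cc(OC)cc(OC)c1Cc1ccc(OCc2ccccc2)cc1)c1cccc(OCc2ccccc2)c1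
F7 | step 3 | (E)-1-(benzyloxy)-3-(2-{2-[4-(benzyloxy)benzyl]-3,5-dimethoxyphenyl}ethenyl)benzene | COc1cc(/C=C/c2cccc(OCc3ccccc3)c2)c(Cc2ccc(OCc3ccccc3)cc2)c(OC)c1
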